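The readings are calculated from invented constants; the scatter is artificial.

In this flask target cannot reach 100% while catalyst intermediate B still holds part of the solid substrate.

- ash: solid substrate 0.25 M; free catalyst 9 mol% (in portions, 4); the very flask that is asked about, followed so far; portions every 15 h
- flask: solid substrate 0.25 M; free catalyst 9 mol% (in portions, 4); time 15 d; the portions of free catalyst follow each other after 15 h, the first at the start

ash run (percent of the solid substrate charged)

| time / d | target / % | catalyst intermediate B / % |
|---|---|---|
| 1.04 | 68.7 | 3.4 |
| 2.08 | 95.7 | 3.9 |
| 3.00 | 97.1 | 3.6 |
| 4.00 | 94.7 | 4.0 |
| 5.00 | 96.0 | 4.4 |
| 6.00 | 95.4 | 4.0 |

(scatter of a reading: 1 percentage point)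

- given per volume of solution although it is solid: solid substrate
- at the start none of the solid substrate is in solution
- what has only dissolved of solid substrate counts as not reacted
- the reaction counts as stopped when no species that holds the solid substrate changes by six tenths of a point or more over the second half of the time

- which holds at 15 d: what has brought the reaction to rest, or that it has not come to rest (for what has run out or reacted, a solid counts together with what of it has only dissolved) (no working catalyst is left / all of the solid substrate has reacted / forward and back rates have come level / it is still moving)
- how much target there is at 15 d, in percent of the solid substrate charged
- how much catalyst intermediate B there is at 15 d, in percent of the solid substrate charged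
- amount of target if the flask were left three thousand times as long, in percent of the solid substrate charged

The bench rule says a catalyst at a few mol% costs no yield, and applied honestly it gives 100% target. The ash run, which is this flask followed so far, refuses that. From 2.08 d on it averages 95.8% target and 3.98% B, together 99.8%. These means cover the whole loading, because the last portion went in at 1.88 d, before the first of them.

So we work with what is left. Of the 9 mol% loading, B, a resting state of the catalyst, takes about half, and 5.02% stays free. Our own reckoning treats B as balanced against free catalyst and target. Free catalyst times target over B, as concentrations, gives 0.302 M, our balance quotient, a reading with the scatter of the means. Divided by the charge it is 1.21, and then B equals the loading times target over target plus that figure.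

The bench rule ends where this loss outgrows the scatter. The ratio of loading to quotient is just 0.0744, yet the loss is 3.98% against a scatter of 1 percentage point. We expect B and target to stay at these means at 15 d.

The forecast says all of the solid substrate has reacted, with 96% target (95% to 97%), 4% B (3.4% to 4.6%) and 96% in the far future (95% to 100%). It calls B “a stable sink, or at least a very slow one”, where we reckon with a balance.

In the flask at 15 d, all of the solid substrate has reacted. Target stands at 95.7%, and at 95.7% in the far future. Catalyst intermediate B stands at 4.31%. Over the second half of the time nothing moves, the largest change being 0 points.

    starting material + free catalyst ⇌ catalyst intermediate A (K = 12.0 M⁻¹, k = 150 M⁻¹ h⁻¹)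
    catalyst intermediate A → catalyst intermediate B (k = 10.0 h⁻¹)
    catalyst intermediate B ⇌ free catalyst + target (K = 0.260 M, k = 1.30 h⁻¹)
    solid substrate ⇌ starting material, rate k4*(cs4 - [starting material]) while solid is left; crystals form when [starting material] > cs4 (solubility = 0.0930 M, k = 0.670 h⁻¹)

Our quotient with 95.7% target gives 3.97% B in this flask, beside the 4.31% computed.

At 36 mol% of free catalyst target no longer stays near the whole charge, so the balance is solved in full. It gives 2.57 as the sum term and 14.9% B, hence 85.1% target. The computed neighbour holds 16.1% B and 83.9% target.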